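**Retrosynthetic overview**
1. The target is C2-symmetric: its 12-membered ring consists of two identical six-carbon segments C11–C7=C6–C5=C4–C15 joined head to tail by two C11–C15′ bonds. Within one segment, C11–H (α to the C12 ester) is conjugated through the C7=C6–C5=C4 diene of the ring-B dienone to the allylic carbon C15, so a single tricyclic monomer with a nucleofuge on C15 is both nucleophile and electrophile.
2. Both C11–C15′ bonds are cut: a Pd/phenoxide-mediated head-to-tail cyclodimerisation of the 15-phenoxy monomer (first bond intermolecular, second bond closes the macrocycle), followed by removal of two silyl groups.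
3. Monomer: C15 by Stille coupling at the C4 dienyl triflate of a ring-B vinylogous β-diketone; the 9-OH by α-face reduction of a C9 ketone.
4. Ring B: Dieckmann-type C7–C8 closure after a tandem Mukaiyama–Michael/aldol assembly on a cyclopropane-fused β-methylcyclopentenone, which sets the quaternary C10.
5. Order of ring formation: cyclopropane and ring A together (carbenoid cyclopropanation of an epoxy-alkene), then ring B, then the macrocycle.

Key step: step 14

Remark: tricyclic compounds carry lindenane numbering (C1–C2–C3 cyclopropane, C14 the methyl on C10, C15 the carbon on C4; β is the face of C14). The epoxide, methyl glycolate, methyl 2-methyl-4-oxobutanoate and all reagents are taken to be purchased.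

Step 1
Reactants: 1 (S)-1,2-epoxyhex-5-ene
Product: 2 (1S,2S,5R)-bicyclo[3.1.0]hexan-2-ol
Conditions: LiTMP (2 equiv), t-BuOMe, 0 °C to rt
Reagents that add atoms: none
Why: Hodgson cyclopropanation: the terminal epoxide carbon is lithiated trans to the chain and the carbenoid adds to the tethered alkene, so the epoxide stereocentre (kept as the carbinol carbon) should fix both cyclopropane stereocentres.

Step 2
Reactants: 2 (1S,2S,5R)-bicyclo[3.1.0]hexan-2-ol
Product: 3 (1S,5R)-bicyclo[3.1.0]hexan-2-one
Conditions: TEMPO (1 mol %), KBr (10 mol %), NaOCl, NaHCO3, CH2Cl2/H2O, 0 °C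
Reagents that add atoms: none
Why: TEMPO/hypochlorite (Anelli) oxidation of the secondary alcohol should leave the cyclopropane stereocentres untouched.

Step 3
Reactants: 3 (1S,5R)-bicyclo[3.1.0]hexan-2-one
Product: 4 (1S,5S)-bicyclo[3.1.0]hex-3-en-2-one
Conditions: IBX (1.5 equiv), DMSO/fluorobenzene, 70 °C
Reagents that add atoms: none
Why: IBX dehydrogenation of the ketone; only the C3 methylene can enolise because the other α-carbon is a cyclopropane bridgehead.

Step 4
Reactants: 4 (1S,5S)-bicyclo[3.1.0]hex-3-en-2-one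
Product: 5 (1S,4R,5S)-4-methylbicyclo[3.1.0]hexan-2-one
Conditions: MeMgBr, CuBr·SMe2 (10 mol %), THF, −40 °C; aq. NH4Cl
Reagents that add atoms: methylmagnesium bromide, C[Mg]Br
Why: Copper-catalysed conjugate addition of the Grignard reagent, expected anti to the cyclopropane methylene; the new stereocentre is removed again in step 5.

Step 5
Reactants: 5 (1S,4R,5S)-4-methylbicyclo[3.1.0]hexan-2-one
Product: 6 (1S,5R)-4-methylbicyclo[3.1.0]hex-3-en-2-one
Conditions: IBX (1.5 equiv), DMSO/fluorobenzene, 75 °C
Reagents that add atoms: none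
Why: A second IBX dehydrogenation should give the β-methyl enone whose β-carbon is the future quaternary C10.

Step 6
Reactants: 7 methyl glycolate
Product: 8 1-methoxy-1,2-bis(trimethylsilyloxy)ethene (E/Z mixture)
Conditions: LiHMDS (2.2 equiv), TMSCl (2.4 equiv), THF, −78 °C to rt
Reagents that add atoms: chlorotrimethylsilane, C[Si](C)(C)Cl
Why: O-Silylation of the hydroxyl group and in situ trapping of the ester enolate is the standard preparation of such a ketene silyl acetal.

Step 7
Reactants: 6 (1S,5R)-4-methylbicyclo[3.1.0]hex-3-en-2-one; 8 1-methoxy-1,2-bis(trimethylsilyloxy)ethene; 9 methyl 2-methyl-4-oxobutanoate (racemic)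
Product: 12 methyl 2-hydroxy-2-[3-(4-methoxy-3-methyl-4-oxobutylidene)-2-methyl-4-oxobicyclo[3.1.0]hexan-2-yl]acetate (C10 set; C9 and C11 epimers; E/Z), via silyl enol ether 10 (not isolated), via aldol bis-silyl ether 11 (not isolated)
Conditions: HNTf2 (3 mol %), CH2Cl2, −78 °C; then 9, −78 to −40 °C; then TsOH·H2O, toluene, 60 °C
Reagents that add atoms: none
Why: Tandem Mukaiyama–Michael addition, Mukaiyama aldol addition and acid-mediated desilylation–dehydration: the ketene acetal should add to the β-carbon of 6 anti to the cyclopropane methylene, which sets quaternary C10 with its methyl cis to that methylene, the regiodefined silyl enol ether then takes up the aldehyde at C5, and the C9 epimers and E/Z isomers are of no consequence because C9 is oxidised in step 8 and the alkene is re-enolised in step 9.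

Step 8
Reactants: 12 alkylidene ketone α-hydroxy ester
Product: 13 methyl 2-[3-(4-methoxy-3-methyl-4-oxobutylidene)-2-methyl-4-oxobicyclo[3.1.0]hexan-2-yl]-2-oxoacetate
Conditions: Dess–Martin periodinane, NaHCO3, CH2Cl2, rt
Reagents that add atoms: none
Why: Dess–Martin oxidation to the non-enolisable α-keto ester removes the unselectively formed C9 stereocentre so that it can be set by reduction in the ring.

Step 9
Reactants: 13 alkylidene ketone α-keto ester
Product: 15 methyl 4,9β-dihydroxy-8-oxo-15-norlindena-4,6-dien-12-oate (vinylogous acid; C11 epimers), via 9-oxo vinylogous diketone 14 (not isolated)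
Conditions: NaOMe (2.0 equiv), MeOH, 0 °C to rt; then NaBH4, −30 °C; 1 M HCl
Reagents that add atoms: none
Why: Dieckmann-type condensation through the γ-carbon (C7) of the enone dienolate onto the C8 ester closes ring B as a six-membered ring (attack through C5 would give a four-membered ring) and is driven by formation of the vinylogous β-diketonate, in which the C4 and C8 carbonyl groups are masked as the enolate so that borohydride should reduce only the C9 ketone, from the α face opposite the axial C14 methyl, setting the 9β-hydroxyl (9R).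

Step 10
Reactants: 15 vinylogous acid 9β-alcohol
Product: 16 methyl 9β-hydroxy-8-oxo-4-(trifluoromethanesulfonyloxy)-15-norlindena-4,6-dien-12-oate
Conditions: PhNTf2, Et3N, DMAP (10 mol %), CH2Cl2, 0 °C
Reagents that add atoms: N-phenylbis(trifluoromethanesulfonimide), O=S(=O)(N(c1ccccc1)S(=O)(=O)C(F)(F)F)C(F)(F)F
Why: O-Triflation of the vinylogous acid should occur at the open C4 oxygen, because the C8 oxygen is flanked by the C7 branch and C9 and is hydrogen-bonded to the 9-OH, and the neutral secondary alcohol does not react with PhNTf2.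

Step 11
Reactants: 16 dienyl triflate 9β-alcohol
Product: 17 methyl 9β-(tert-butyldimethylsilyloxy)-8-oxo-4-(trifluoromethanesulfonyloxy)-15-norlindena-4,6-dien-12-oate
Conditions: TBSOTf, 2,6-lutidine, CH2Cl2, −40 to 0 °C
Reagents that add atoms: tert-butyldimethylsilyl trifluoromethanesulfonate, CC(C)(C)[Si](C)(C)OS(=O)(=O)C(F)(F)F
Why: Silylation of the hindered secondary alcohol protects the α-ketol against O-allylation and enediol epimerisation in the later basic steps.

Step 12
Reactants: 17 dienyl triflate TBS ether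
Product: 18 methyl 9β-(tert-butyldimethylsilyloxy)-15-hydroxy-8-oxolindena-4,6-dien-12-oate
Conditions: Bu3SnCH2OH, Pd(PPh3)4 (5 mol %), LiCl, dioxane, 90 °C
Reagents that add atoms: (tributylstannyl)methanol, CCCC[Sn](CO)(CCCC)CCCC
Why: Stille coupling of the electron-poor dienyl triflate with the hydroxymethylstannane should introduce C15 at C4 without touching the dienone.

Step 13
Reactants: 18 allylic alcohol
Product: 19 methyl 9β-(tert-butyldimethylsilyloxy)-8-oxo-15-phenoxylindena-4,6-dien-12-oate
Conditions: PhOH, PPh3, DIAD, THF, 0 °C to rt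
Reagents that add atoms: phenol, Oc1ccccc1
Why: Mitsunobu etherification of the primary allylic alcohol (SN2 at C15; SN2′ at the fully substituted C5 is not possible) installs a nucleofuge that phenoxide and Pd(0) can take off and put back reversibly.

Step 14
Reactants: 19 15-phenoxy monomer (two molecules)
Product: 22 9,9′-bis-O-(tert-butyldimethylsilyl)cycloshizukaol A, via triene 20 (not isolated), via seco-dimer 21 (not isolated)
Conditions: Pd2(dba)3·CHCl3 (5 mol %), dppe (12 mol %), LiOPh (20 mol %), THF, 45 °C, 19 added by syringe pump over 12 h, 2 mM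
Reagents that add atoms: none
Why: Proposed new method: Pd(0) ionises the C15–OPh bond and phenoxide removes the vinylogously acidified C11–H, so each molecule of 19 is both an η3-allyl electrophile (C15 terminus) and, as its lithium trienolate, a C11 nucleophile, while triene 20 formed by 1,6-elimination is a reservoir that phenol/phenoxide and Pd(0) return to the cycle (and that the trienolate can also capture by 1,8-addition); the first, intermolecular C11–C15′ alkylation gives 21, whose ether-bearing unit now has a quaternary C11, cannot eliminate and is ionised again, and the remaining C11–H trienolate then attacks that C15 terminus intramolecularly. The closest known reaction types are the Tsuji–Trost allylic alkylation of ester enolates with allyl aryl ethers and its macrocyclising variant, and the head-to-tail [6+6] cyclodimerisation of p-quinodimethanes generated by 1,6-elimination; new is their use for the cyclodimerisation of a cross-conjugated trienoate. The one ring closed is the 12-membered carbocycle, by exo attack of C11 on the CH2 terminus of the allyl (palladium leaves outside the ring and the C4=C5 double bond ends up endocyclic). Each C11 stereocentre should arise by attack on the α face of the lithium-chelated trienolate (ester oxygen and C8=O bridged by Li+, so the ester is syn to C8 and the methyl syn to H6), the face away from the C14 methyl, the cyclopropane methylene and the 9-OTBS group, which corresponds to 11R, and in the ring closure the C2-symmetric, antiparallel α-face-to-α-face arrangement of the two dienone planes demands the same sense. The step needs C- over O-alkylation and α (C11) over γ/ε attack, secured by the soft η3-allyl electrophile and by re-ionisation of any O-allyl product, attack at C15 and not C5, secured because C5 is a fully substituted ring-fusion carbon, and ring closure over chain growth, favoured by slow addition at high dilution. A seco-dimer with a mis-set C11 should close slowly and can revert by retro-1,8-addition through 20, whereas the cyclic dimer has no C11–H left and is the sink.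

Step 15
Reactants: 22 9,9′-bis-O-(tert-butyldimethylsilyl)cycloshizukaol A
Product: 23 cycloshizukaol A
Conditions: HF·pyridine, pyridine, THF, 0 °C to rt
Reagents that add atoms: none
Why: Fluoride-mediated cleavage of the two secondary TBS ethers under buffered conditions that should neither epimerise the α-ketols nor touch the methyl esters.

**Compound list**
1 | (S)-1,2-epoxyhex-5-ene [(S)-2-(but-3-en-1-yl)oxirane] | C=CCC[C@H]1CO1 | starting material
2 | (1S,2S,5R)-bicyclo[3.1.0]hexan-2-ol (OH trans to the cyclopropane) | O[C@H]1CC[C@@H]2C[C@H]12 | intermediate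
3 | (1S,5R)-bicyclo[3.1.0]hexan-2-one | O=C1CC[C@@H]2C[C@H]12 | intermediate
4 | (1S,5S)-bicyclo[3.1.0]hex-3-en-2-one | O=C1C=C[C@@H]2C[C@H]12 | intermediate
5 | (1S,4R,5S)-4-methylbicyclo[3.1.0]hexan-2-one (methyl anti to the cyclopropane methylene) | C[C@@H]1CC(=O)[C@H]2C[C@@H]12 | intermediate
6 | (1S,5R)-4-methylbicyclo[3.1.0]hex-3-en-2-one | CC1=CC(=O)[C@H]2C[C@@H]12 | intermediate
7 | methyl glycolate | COC(=O)CO | starting material
8 | 1-methoxy-1,2-bis(trimethylsilyloxy)ethene (E/Z) | COC(O[Si](C)(C)C)=CO[Si](C)(C)C | intermediate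
9 | methyl 2-methyl-4-oxobutanoate (racemic) | COC(=O)C(C)CC=O | starting material
10 | methyl 2-(trimethylsilyloxy)-2-[2-methyl-4-(trimethylsilyloxy)bicyclo[3.1.0]hex-3-en-2-yl]acetate, new C–C bond anti to the cyclopropane methylene (C9 epimers) | COC(=O)C(O[Si](C)(C)C)[C@]1(C)C=C(O[Si](C)(C)C)[C@H]2C[C@@H]12 | intermediate
11 | methyl 2-(trimethylsilyloxy)-2-{3-[4-methoxy-3-methyl-4-oxo-1-(trimethylsilyloxy)butyl]-2-methyl-4-oxobicyclo[3.1.0]hexan-2-yl}acetate (diastereomers at the uncontrolled centres) | COC(=O)C(C)CC(O[Si](C)(C)C)C1C(=O)[C@H]2C[C@H]2[C@]1(C)C(O[Si](C)(C)C)C(=O)OC | intermediate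
12 | methyl 2-hydroxy-2-[3-(4-methoxy-3-methyl-4-oxobutylidene)-2-methyl-4-oxobicyclo[3.1.0]hexan-2-yl]acetate (C9, C11 epimers; E/Z) | COC(=O)C(C)CC=C1C(=O)[C@H]2C[C@H]2[C@]1(C)C(O)C(=O)OC | intermediate
13 | methyl 2-[3-(4-methoxy-3-methyl-4-oxobutylidene)-2-methyl-4-oxobicyclo[3.1.0]hexan-2-yl]-2-oxoacetate | COC(=O)C(C)CC=C1C(=O)[C@H]2C[C@H]2[C@]1(C)C(=O)C(=O)OC | intermediate
14 | methyl 4-hydroxy-8,9-dioxo-15-norlindena-4,6-dien-12-oate (in the flask as its sodium enolate) | COC(=O)C(C)C1=CC2=C(O)[C@@H]3[C@H]([C@]2(C)C(=O)C1=O)C3 | intermediate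
15 | methyl 4,9β-dihydroxy-8-oxo-15-norlindena-4,6-dien-12-oate | COC(=O)C(C)C1=CC2=C(O)[C@@H]3[C@H]([C@]2(C)[C@@H](O)C1=O)C3 | intermediate
16 | methyl 9β-hydroxy-8-oxo-4-(trifluoromethanesulfonyloxy)-15-norlindena-4,6-dien-12-oate | COC(=O)C(C)C1=CC2=C(OS(=O)(=O)C(F)(F)F)[C@@H]3[C@H]([C@]2(C)[C@@H](O)C1=O)C3 | intermediate
17 | methyl 9β-(tert-butyldimethylsilyloxy)-8-oxo-4-(trifluoromethanesulfonyloxy)-15-norlindena-4,6-dien-12-oate | COC(=O)C(C)C1=CC2=C(OS(=O)(=O)C(F)(F)F)[C@@H]3[C@H]([C@]2(C)[C@@H](O[Si](C)(C)C(C)(C)C)C1=O)C3 | intermediate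
18 | methyl 9β-(tert-butyldimethylsilyloxy)-15-hydroxy-8-oxolindena-4,6-dien-12-oate | COC(=O)C(C)C1=CC2=C(CO)[C@@H]3[C@H]([C@]2(C)[C@@H](O[Si](C)(C)C(C)(C)C)C1=O)C3 | intermediate
19 | methyl 9β-(tert-butyldimethylsilyloxy)-8-oxo-15-phenoxylindena-4,6-dien-12-oate | COC(=O)C(C)C1=CC2=C(COc4ccccc4)[C@@H]3[C@H]([C@]2(C)[C@@H](O[Si](C)(C)C(C)(C)C)C1=O)C3 | intermediate
20 | methyl 9β-(tert-butyldimethylsilyloxy)-8-oxolindena-4(15),5,7(11)-trien-12-oate (7(11) geometry not fixed) | COC(=O)C(C)=C1C=C2C(=C)[C@@H]3[C@H]([C@]2(C)[C@@H](O[Si](C)(C)C(C)(C)C)C1=O)C3 | intermediate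
21 | seco-dimer: the quaternary (11R) C11 of a 15-phenoxy unit is bonded to C15 of a second unit that still carries C11–H; both 9β-OTBS | COC(=O)C(C)C1=CC2=C(C[C@@](C)(C(=O)OC)C3=CC4=C(COc6ccccc6)[C@@H]5[C@H]([C@]4(C)[C@@H](O[Si](C)(C)C(C)(C)C)C3=O)C5)[C@@H]3[C@H]([C@]2(C)[C@@H](O[Si](C)(C)C(C)(C)C)C1=O)C3 | intermediate
22 | 9,9′-bis-O-(tert-butyldimethylsilyl)cycloshizukaol A | COC(=O)[C@]1(C)CC2=C3C=C(C(=O)[C@H](O[Si](C)(C)C(C)(C)C)[C@@]3(C)[C@@H]3C[C@H]23)[C@](C)(C(=O)OC)CC2=C3C=C1C(=O)[C@H](O[Si](C)(C)C(C)(C)C)[C@@]3(C)[C@@H]1C[C@H]21 | intermediate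
23 | cycloshizukaol A | COC(=O)[C@]1(C)CC2=C3C=C(C(=O)[C@H](O)[C@@]3(C)[C@@H]3C[C@H]23)[C@](C)(C(=O)OC)CC2=C3C=C1C(=O)[C@H](O)[C@@]3(C)[C@@H]1C[C@H]21 | target

**Step count and risks**
Total steps: 15. Longest linear sequence: 14 steps (1 to 23 through steps 1–5 and 7–15; step 6 prepares 8 from 7).

Step 14 (Proposed new method). What may go wrong: chain growth to open or larger cyclic oligomers, [4+2] self-addition of the triene, and incomplete facial control at the first C11 may outrun the cyclodimerisation. The fallback makes the two bonds separately by known chemistry; it sets out from 18 and 19 and comes back at 22. Alcohol 18 is silylated (TESCl, imidazole) to the 15-O-triethylsilyl ether F1. Its lithium trienolate (LiHMDS, THF, −78 °C) is added to triene 20, generated separately from 19 with LiHMDS at −78 °C; 1,8-conjugate addition and protonation should give the seco-dimer TES ether F2, with C11 epimers separated at this stage. Selective removal of the primary silyl group (PPTS, MeOH) gives the seco-dimer allylic alcohol F3, and Boc2O/DMAP gives the seco-dimer tert-butyl carbonate F4. A Tsuji–Trost macrocyclisation (Pd(PPh3)4, dppe, THF, 60 °C, 1 mM) then forms the last C11–C15′ bond and gives 22.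

Step 7. What may go wrong: 1,2-addition of the ketene acetal to the carbonyl group, or acid-triggered cyclopropane migration and aromatisation of the activated bicyclo[3.1.0]hexenone, may take the place of conjugate addition at the hindered β-carbon. The fallback sets out from 6 and comes back at 12. Copper-mediated vinyl transfer (vinylMgBr, CuBr·SMe2, TMSCl, −78 °C, anti to the cyclopropane) gives the vinyl silyl enol ether F5. A Mukaiyama aldol reaction with 9 (BF3·OEt2) gives the aldol F6, and TsOH-mediated dehydration gives the vinyl enone F7. Chemoselective dihydroxylation of the electron-rich vinyl group (OsO4 cat., NMO) gives the diol F8, TEMPO/NaOCl/NaClO2 oxidation of its primary alcohol gives the α-hydroxy acid F9, and TMSCHN2 gives 12.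

Step 9. What may go wrong: aldol closure of the dienolate onto the C9 ketone (five-membered ring) or methoxide cleavage of the α-keto ester may compete with acylation at C8, and borohydride may over-reduce. The fallback masks the C9 oxygen during ring closure; it sets out from 12 and comes back at 15. TBSOTf/2,6-lutidine gives the silyl ether F10, and KOt-Bu (THF, 0 °C) closes ring B to the 9-silyloxy vinylogous diketone F11 (C9 epimers). HF·pyridine gives the 9-hydroxy vinylogous diketone F12 (C9 epimers), Cu(OAc)2 in aqueous acetic acid oxidises the α-ketol to 14, now isolated, and NaBH4 at −30 °C converts 14 into 15 as in the main route.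

Further compounds
F1 | step 14 | 15-O-triethylsilyl ether of 18 | COC(=O)C(C)C1=CC2=C(CO[Si](CC)(CC)CC)[C@@H]3[C@H]([C@]2(C)[C@@H](O[Si](C)(C)C(C)(C)C)C1=O)C3
F2 | step 14 | seco-dimer TES ether (as 21 with OSiEt3 in place of OPh) | COC(=O)C(C)C1=CC2=C(C[C@@](C)(C(=O)OC)C3=CC4=C(CO[Si](CC)(CC)CC)[C@@H]5[C@H]([C@]4(C)[C@@H](O[Si](C)(C)C(C)(C)C)C3=O)C5)[C@@H]3[C@H]([C@]2(C)[C@@H](O[Si](C)(C)C(C)(C)C)C1=O)C3
F3 | step 14 | seco-dimer allylic alcohol | COC(=O)C(C)C1=CC2=C(C[C@@](C)(C(=O)OC)C3=CC4=C(CO)[C@@H]5[C@H]([C@]4(C)[C@@H](O[Si](C)(C)C(C)(C)C)C3=O)C5)[C@@H]3[C@H]([C@]2(C)[C@@H](O[Si](C)(C)C(C)(C)C)C1=O)C3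
F4 | step 14 | seco-dimer tert-butyl carbonate | COC(=O)C(C)C1=CC2=C(C[C@@](C)(C(=O)OC)C3=CC4=C(COC(=O)OC(C)(C)C)[C@@H]5[C@H]([C@]4(C)[C@@H](O[Si](C)(C)C(C)(C)C)C3=O)C5)[C@@H]3[C@H]([C@]2(C)[C@@H](O[Si](C)(C)C(C)(C)C)C1=O)C3
F5 | step 7 | trimethylsilyl enol ether of 4-methyl-4-vinylbicyclo[3.1.0]hexan-2-one (vinyl anti to the cyclopropane methylene) | C=C[C@]1(C)C=C(O[Si](C)(C)C)[C@H]2C[C@@H]12
F6 | step 7 | methyl 4-hydroxy-2-methyl-4-(2-methyl-4-oxo-2-vinylbicyclo[3.1.0]hexan-3-yl)butanoate | COC(=O)C(C)CC(O)C1C(=O)[C@H]2C[C@H]2[C@]1(C)C=C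
F7 | step 7 | methyl 2-methyl-4-(2-methyl-4-oxo-2-vinylbicyclo[3.1.0]hexan-3-ylidene)butanoate | COC(=O)C(C)CC=C1C(=O)[C@H]2C[C@H]2[C@]1(C)C=C
F8 | step 7 | diol from dihydroxylation of the vinyl group of F7 | COC(=O)C(C)CC=C1C(=O)[C@H]2C[C@H]2[C@]1(C)C(O)CO
F9 | step 7 | α-hydroxy acid corresponding to 12 (free CO2H at C8) | COC(=O)C(C)CC=C1C(=O)[C@H]2C[C@H]2[C@]1(C)C(O)C(=O)O
F10 | step 9 | 9-O-TBS ether of 12 | COC(=O)C(C)CC=C1C(=O)[C@H]2C[C@H]2[C@]1(C)C(O[Si](C)(C)C(C)(C)C)C(=O)OC
F11 | step 9 | methyl 9-(tert-butyldimethylsilyloxy)-4-hydroxy-8-oxo-15-norlindena-4,6-dien-12-oate (C9 epimers) | COC(=O)C(C)C1=CC2=C(O)[C@@H]3[C@H]([C@]2(C)C(O[Si](C)(C)C(C)(C)C)C1=O)C3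
F12 | step 9 | methyl 4,9-dihydroxy-8-oxo-15-norlindena-4,6-dien-12-oate (C9 epimers) | COC(=O)C(C)C1=CC2=C(O)[C@@H]3[C@H]([C@]2(C)C(O)C1=O)C3
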